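**Retrosynthetic overview** (ring numbered as in shikimic acid: C1 carries CO2Me, C2 is the vinylic CH, C3 carries OAc, C4 and C5 carry the 2-methylbutanoates, C6 is CH2)
1. End game: target 14 from diol 12 and two equivalents of acid 13; 12 from acetonide 11; 11 from the 3-epi alcohol 10 by an invertive Mitsunobu delivery of acetate at C3.
2. Key disconnection: the ring bond C2–C3 of the cyclohexene. Alcohol 10 comes from the acyclic nitro aldehyde 8 by intramolecular Henry ring closure, followed in the same flask by loss of HNO2, which creates C1=C2.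
3. Enabling feature: C2 is the β-carbon of the C1=C2–CO2Me enoate and its ring neighbour C3 is oxygenated. C2 can therefore be carried as an acidic CH2NO2 group β to the ester (a masked acrylate β-anion) and C3 as an aldehyde; the nitro group then leaves together with the C1–H.
4. Aldehyde 8 comes from triflate 3 (C3–C6 with the trans-4,5-diol, bought as D-threitol acetonide 1) and methyl 3-nitropropanoate 4 (C1, C2, ester carbon) by C-alkylation of the dianion.
5. Ring order: the target has one ring; the cyclohexene is closed in step 6, trans-fused to the temporary dioxolane on O4/O5 that comes from 1 and is removed in step 8.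

Key step: step 6

Assumption: both side chains of the target are read as (R)-2-methylbutanoyl, and 1 (D-threitol series), 4 and 13 are taken as purchasable in the stated form.

**Step 1**
Reactants: 1 (4R,5R)-2,2-dimethyl-1,3-dioxolane-4,5-dimethanol
Product: 2 [(4R,5R)-5-({[tert-butyl(dimethyl)silyl]oxy}methyl)-2,2-dimethyl-1,3-dioxolan-4-yl]methanol
Conditions: NaH (1.0 equiv), THF, 0 °C; then TBSCl (1.0 equiv), 0 °C to rt
Reagents that add atoms: tert-butyldimethylsilyl chloride, CC(C)(C)[Si](C)(C)Cl
Why: Monosilylation of a C2-symmetric diol through its monosodium alkoxide (O-silylation); the two hydroxyls are homotopic, so one constitution should result and no stereocenter is touched.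

**Step 2**
Reactants: 2 [(4R,5R)-5-({[tert-butyl(dimethyl)silyl]oxy}methyl)-2,2-dimethyl-1,3-dioxolan-4-yl]methanol
Product: 3 [(4R,5R)-5-({[tert-butyl(dimethyl)silyl]oxy}methyl)-2,2-dimethyl-1,3-dioxolan-4-yl]methyl trifluoromethanesulfonate
Conditions: Tf2O, 2,6-lutidine, CH2Cl2, −78 °C; short cold work-up, used crude
Reagents that add atoms: trifluoromethanesulfonic anhydride, O=S(=O)(OS(=O)(=O)C(F)(F)F)C(F)(F)F
Why: O-sulfonylation of the primary alcohol gives the triflate, the leaving group needed for SN2 at a β-oxygenated primary carbon; no stereocenter is touched.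

**Step 3**
Reactants: 3 [(4R,5R)-5-({[tert-butyl(dimethyl)silyl]oxy}methyl)-2,2-dimethyl-1,3-dioxolan-4-yl]methyl trifluoromethanesulfonate; 4 methyl 3-nitropropanoate
Product: 6 methyl 3-[(4R,5R)-5-({[tert-butyl(dimethyl)silyl]oxy}methyl)-2,2-dimethyl-1,3-dioxolan-4-yl]-2-(nitromethyl)propanoate, via dilithiated methyl 3-nitropropanoate 5 (not isolated)
Conditions: 4, LiN(iPr)2 (2.1 equiv), THF/DMPU, −78 °C; then 3, −78 to −30 °C; AcOH, −78 °C
Reagents that add atoms: none
Why: SN2 C-alkylation of doubly deprotonated 3-nitropropanoate, which is known to react with alkylating agents at the carbon α to the ester while the nitronate survives; the new stereocenter at that carbon is not controlled and is erased in step 6.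

**Step 4**
Reactants: 6 methyl 3-[(4R,5R)-5-({[tert-butyl(dimethyl)silyl]oxy}methyl)-2,2-dimethyl-1,3-dioxolan-4-yl]-2-(nitromethyl)propanoate
Product: 7 methyl 3-[(4R,5R)-5-(hydroxymethyl)-2,2-dimethyl-1,3-dioxolan-4-yl]-2-(nitromethyl)propanoate
Conditions: HF·pyridine, pyridine, THF, 0 °C to rt
Reagents that add atoms: none
Why: Desilylation with buffered HF·pyridine frees the primary alcohol without exposing the base-labile β-nitro ester to basic fluoride; no stereocenter is changed.

**Step 5**
Reactants: 7 methyl 3-[(4R,5R)-5-(hydroxymethyl)-2,2-dimethyl-1,3-dioxolan-4-yl]-2-(nitromethyl)propanoate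
Product: 8 methyl 3-[(4R,5S)-5-formyl-2,2-dimethyl-1,3-dioxolan-4-yl]-2-(nitromethyl)propanoate
Conditions: Dess–Martin periodinane, CH2Cl2, 0 °C; Na2S2O3/NaHCO3 work-up; used at once
Reagents that add atoms: none
Why: Dess–Martin oxidation gives the α-alkoxy aldehyde under non-basic conditions, so neither epimerization next to the formyl group nor premature loss of nitrous acid is expected.

**Step 6**
Reactants: 8 methyl 3-[(4R,5S)-5-formyl-2,2-dimethyl-1,3-dioxolan-4-yl]-2-(nitromethyl)propanoate
Product: 10 methyl 3-epi-shikimate 4,5-O-isopropylidene acetal, via nitrocyclohexanol 9 (not isolated)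
Conditions: Et3N (0.2 equiv), CH2Cl2, 0 °C until 8 is consumed; then DBU (2.0 equiv), 0 °C to rt
Reagents that add atoms: none
Why: Triethylamine deprotonates the CH2NO2 carbon (C2) and the nitronate adds to the formyl carbon (C3) in an intramolecular Henry reaction; DBU then removes the C1–H α to the ester and nitrite leaves from C2 (E1cB), which creates the C1=C2 enoate. The closest known reaction types are the base-mediated nitroaldol cyclization of 6-nitro aldehydes to nitrocyclohexanols and the DBU-induced loss of nitrous acid from β-nitro esters, in which a 3-nitropropanoate serves as an acrylate β-anion equivalent. The six-membered carbocycle closes in a 6-exo-trig mode (nitronate carbon onto C=O), trans-fused to the dioxolane. C3 is the only new stereocenter that survives (C1 and C2 are erased by the elimination): because the nitroaldol is reversible, it should be set under thermodynamic control in the ring locked by the trans-fused dioxolane, with the hydroxyl equatorial and therefore trans to O4 (3-epi series). The step needs ring closure before nitrite loss, elimination toward C1 and not dehydration to a nitroalkene, and retention of configuration next to the formyl group; these should be secured by the large acidity gap between CH2NO2 and the ester α-H (weak base first, DBU second), by the free hydroxyl being a poor leaving group, and by the low temperature.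

**Step 7**
Reactants: 10 methyl 3-epi-shikimate 4,5-O-isopropylidene acetal
Product: 11 methyl (3R,4S,5R)-3-acetoxy-4,5-(isopropylidenedioxy)cyclohex-1-ene-1-carboxylate
Conditions: AcOH (1.5 equiv), PPh3, DIAD, THF, 0 °C
Reagents that add atoms: acetic acid, CC(=O)O
Why: Mitsunobu reaction, in which the C3 hydroxyl is activated and displaced by acetate in an SN2 process with inversion, turning the 3,4-trans alcohol into the 3,4-cis acetate of the target; C4 and C5 are untouched.

**Step 8**
Reactants: 11 methyl (3R,4S,5R)-3-acetoxy-4,5-(isopropylidenedioxy)cyclohex-1-ene-1-carboxylate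
Product: 12 methyl (3R,4S,5R)-3-acetoxy-4,5-dihydroxycyclohex-1-ene-1-carboxylate
Conditions: TFA/H2O (4:1), CH2Cl2, 0 °C; toluene azeotrope; used crude
Reagents that add atoms: none
Why: Acid-catalysed acetal hydrolysis of the strained trans-fused isopropylidene acetal releases the 4,5-diol, and a cold acidic medium is chosen because migration of the cis-3-acetate to O4 is base-promoted; no stereocenter is changed.

**Step 9**
Reactants: 12 methyl (3R,4S,5R)-3-acetoxy-4,5-dihydroxycyclohex-1-ene-1-carboxylate; 13 (R)-2-methylbutanoic acid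
Product: 14 methyl (3R,4S,5R)-3-acetoxy-4,5-bis{[(2R)-2-methylbutanoyl]oxy}cyclohex-1-ene-1-carboxylate
Conditions: 13 (3 equiv), N,N'-diisopropylcarbodiimide (3 equiv), DMAP (0.2 equiv), CH2Cl2, 0 °C to rt
Reagents that add atoms: none
Why: Steglich esterification acylates both secondary hydroxyls; the ring stereocenters are untouched and the α-stereocenter of the acid should be retained because no strong base and no ketene-forming acid chloride is involved.

**Compound list**
1 | (4R,5R)-2,2-dimethyl-1,3-dioxolane-4,5-dimethanol (2,3-O-isopropylidene-D-threitol) | OC[C@H]1OC(C)(C)O[C@@H]1CO | starting material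
2 | [(4R,5R)-5-({[tert-butyl(dimethyl)silyl]oxy}methyl)-2,2-dimethyl-1,3-dioxolan-4-yl]methanol | CC(C)(C)[Si](C)(C)OC[C@H]1OC(C)(C)O[C@@H]1CO | intermediate
3 | [(4R,5R)-5-({[tert-butyl(dimethyl)silyl]oxy}methyl)-2,2-dimethyl-1,3-dioxolan-4-yl]methyl trifluoromethanesulfonate | CC(C)(C)[Si](C)(C)OC[C@H]1OC(C)(C)O[C@@H]1COS(=O)(=O)C(F)(F)F | intermediate
4 | methyl 3-nitropropanoate | COC(=O)CC[N+](=O)[O-] | starting material
5 | dilithium salt of doubly deprotonated methyl 3-nitropropanoate (ester enolate and nitronate) | [Li+].[Li+].COC([O-])=CC=[N+]([O-])[O-] | intermediate (not isolated)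
6 | methyl 3-[(4R,5R)-5-({[tert-butyl(dimethyl)silyl]oxy}methyl)-2,2-dimethyl-1,3-dioxolan-4-yl]-2-(nitromethyl)propanoate, both epimers at C2 of the propanoate | CC(C)(C)[Si](C)(C)OC[C@H]1OC(C)(C)O[C@@H]1CC(C(=O)OC)C[N+](=O)[O-] | intermediate
7 | methyl 3-[(4R,5R)-5-(hydroxymethyl)-2,2-dimethyl-1,3-dioxolan-4-yl]-2-(nitromethyl)propanoate, both epimers at C2 of the propanoate | OC[C@H]1OC(C)(C)O[C@@H]1CC(C(=O)OC)C[N+](=O)[O-] | intermediate
8 | methyl 3-[(4R,5S)-5-formyl-2,2-dimethyl-1,3-dioxolan-4-yl]-2-(nitromethyl)propanoate, both epimers at C2 of the propanoate | O=C[C@H]1OC(C)(C)O[C@@H]1CC(C(=O)OC)C[N+](=O)[O-] | intermediate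
9 | methyl 7-hydroxy-2,2-dimethyl-6-nitrohexahydro-1,3-benzodioxole-5-carboxylate, trans-fused, drawn as the expected major isomer with hydroxyl, nitro and ester groups all equatorial (shikimate numbering: 3-OH trans to O4, 2-NO2, 1-CO2Me); in equilibrium with its epimers | CC1(C)O[C@@H]2[C@@H](O)[C@H]([N+](=O)[O-])[C@@H](C(=O)OC)C[C@H]2O1 | intermediate (not isolated)
10 | methyl 3-epi-shikimate 4,5-O-isopropylidene acetal, methyl (3S,4R,5R)-3-hydroxy-4,5-(isopropylidenedioxy)cyclohex-1-ene-1-carboxylate (3-OH trans to O4, O4 trans to O5, C4 and C5 as in shikimic acid) | CC1(C)O[C@@H]2[C@@H](O)C=C(C(=O)OC)C[C@H]2O1 | intermediate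
11 | methyl (3R,4S,5R)-3-acetoxy-4,5-(isopropylidenedioxy)cyclohex-1-ene-1-carboxylate (methyl 3-O-acetylshikimate 4,5-acetonide) | CC1(C)O[C@@H]2[C@H](OC(C)=O)C=C(C(=O)OC)C[C@H]2O1 | intermediate
12 | methyl (3R,4S,5R)-3-acetoxy-4,5-dihydroxycyclohex-1-ene-1-carboxylate (methyl 3-O-acetylshikimate) | O[C@@H]1[C@H](OC(C)=O)C=C(C(=O)OC)C[C@H]1O | intermediate
13 | (R)-2-methylbutanoic acid | CC[C@@H](C)C(=O)O | starting material
14 | methyl (3R,4S,5R)-3-acetoxy-4,5-bis{[(2R)-2-methylbutanoyl]oxy}cyclohex-1-ene-1-carboxylate | CC[C@@H](C)C(=O)O[C@@H]1[C@H](OC(C)=O)C=C(C(=O)OC)C[C@H]1OC(=O)[C@H](C)CC | target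

**Total step count:** 9. **Longest linear sequence:** 9 steps (1 to 14).

**Steps most likely to fail**

Step 6. The nitroaldol is reversible, so the C3 epimers equilibrate and the faster-eliminating one is drained; facial selectivity at C3 may therefore be poor. Nitrite may also be lost before the ring closes. The fallback sets out from 10 as obtained (mixed at C3) and comes back at 10. The allylic alcohol mixture would be oxidized with Dess–Martin periodinane in CH2Cl2 to the single enone, methyl 3-dehydroshikimate 4,5-O-isopropylidene acetal F1. Luche reduction (NaBH4, CeCl3·7H2O, MeOH, −78 °C) should then deliver hydride axially onto the half-chair locked by the trans-fused dioxolane and give the pseudo-equatorial 3,4-trans alcohol 10.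

Step 3. The strongly basic dianion may not displace the triflate cleanly: SN2 at the β-oxygenated carbon may be slow, the triflate may decompose, or the nitronate oxygen may be alkylated. The fallback sets out from 3 and comes back at 6; it builds the C1–C2 bond by a nitroaldol on a keto ester instead.
- Triflate 3 would be alkylated with the soft sodium salt of methyl 1,3-dithiane-2-carboxylate (NaH, DMF, 0 °C) to give methyl 2-{[(4R,5R)-5-({[tert-butyl(dimethyl)silyl]oxy}methyl)-2,2-dimethyl-1,3-dioxolan-4-yl]methyl}-1,3-dithiane-2-carboxylate F2.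
- The dithiane would be removed (MeI, CaCO3, aqueous MeCN) to give the α-keto ester methyl 3-[(4R,5R)-5-({[tert-butyl(dimethyl)silyl]oxy}methyl)-2,2-dimethyl-1,3-dioxolan-4-yl]-2-oxopropanoate F3.
- A Henry reaction with nitromethane (Et3N) would give the tertiary nitro alcohol methyl 3-[(4R,5R)-5-({[tert-butyl(dimethyl)silyl]oxy}methyl)-2,2-dimethyl-1,3-dioxolan-4-yl]-2-hydroxy-2-(nitromethyl)propanoate F4.
- Dehydration (trifluoroacetic anhydride, Et3N, CH2Cl2, −20 °C) would give the β-nitroacrylate methyl 2-{[(4R,5R)-5-({[tert-butyl(dimethyl)silyl]oxy}methyl)-2,2-dimethyl-1,3-dioxolan-4-yl]methyl}-3-nitroprop-2-enoate F5.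
- Conjugate reduction of the nitroalkene (NaBH4, THF/MeOH, 0 °C) would give 6.

Step 7. The activated allylic oxygen may be lost by elimination (diene formation, then aromatization), or inversion may be incomplete. The fallback sets out from 10 and comes back at 11; it replaces the in situ redox activation by a stepwise sulfonate displacement. Alcohol 10 would be converted (Tf2O, pyridine, CH2Cl2, −20 °C) into the allylic triflate methyl 3-epi-shikimate 4,5-O-isopropylidene acetal 3-O-triflate F6. The triflate would then be displaced with tetrabutylammonium acetate (toluene, 0 °C to rt) in an SN2 reaction with inversion to give 11.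

**Further compounds**
F1 | step 6 | methyl 3-dehydroshikimate 4,5-O-isopropylidene acetal | CC1(C)O[C@@H]2C(=O)C=C(C(=O)OC)C[C@H]2O1
F2 | step 3 | methyl 2-{[(4R,5R)-5-({[tert-butyl(dimethyl)silyl]oxy}methyl)-2,2-dimethyl-1,3-dioxolan-4-yl]methyl}-1,3-dithiane-2-carboxylate | COC(=O)C1(C[C@H]2OC(C)(C)O[C@@H]2CO[Si](C)(C)C(C)(C)C)SCCCS1
F3 | step 3 | methyl 3-[(4R,5R)-5-({[tert-butyl(dimethyl)silyl]oxy}methyl)-2,2-dimethyl-1,3-dioxolan-4-yl]-2-oxopropanoate | COC(=O)C(=O)C[C@H]1OC(C)(C)O[C@@H]1CO[Si](C)(C)C(C)(C)C
F4 | step 3 | methyl 3-[(4R,5R)-5-({[tert-butyl(dimethyl)silyl]oxy}methyl)-2,2-dimethyl-1,3-dioxolan-4-yl]-2-hydroxy-2-(nitromethyl)propanoate | COC(=O)C(O)(C[N+](=O)[O-])C[C@H]1OC(C)(C)O[C@@H]1CO[Si](C)(C)C(C)(C)C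
F5 | step 3 | methyl 2-{[(4R,5R)-5-({[tert-butyl(dimethyl)silyl]oxy}methyl)-2,2-dimethyl-1,3-dioxolan-4-yl]methyl}-3-nitroprop-2-enoate | COC(=O)C(=C[N+](=O)[O-])C[C@H]1OC(C)(C)O[C@@H]1CO[Si](C)(C)C(C)(C)C
F6 | step 7 | methyl 3-epi-shikimate 4,5-O-isopropylidene acetal 3-O-trifluoromethanesulfonate | CC1(C)O[C@@H]2[C@@H](OS(=O)(=O)C(F)(F)F)C=C(C(=O)OC)C[C@H]2O1
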